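The route rests on disconnecting the tertiary O1–C6 bond of the 1,2-dioxane ring, which lies next to the C7 methylene: a peroxide already attached to C3 can close onto an E C6=C7 alkene if an electrophile is held temporarily on C7. In one operation, Hg(O2CCF3)2 then NaBH4 forms O1–C6, closes the six-membered peroxide ring and sets C6 under control of the C4 methyl centre, leaving C7 as CH2. The substrate is an acyclic hydroperoxy methyl ketal of a β-keto ester carrying the C4 and C8 centres, assembled by copper-catalysed alkyl coupling, Wittig olefination, oxazolidinone alkylation and malonate homologation.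

Key step: step 10

Remark on the chemistry: atoms are numbered along the chain (C1 carboxyl carbon, C3 hemiketal carbon bearing O2, C6 bearing O1, C8 the side-chain methyl centre, phenyl on C16). The target is (3S,4R,6S,8R); its 3S hemiketal (axial OH, equatorial CH2CO2H) is assumed to be the anomer favoured at equilibrium, so C3 epimer mixtures are carried from 19 to 22 and should converge in step 12.

Step 1
Reactants: 1 (7-bromoheptyl)benzene; 2 (S)-3-bromo-2-methylpropan-1-ol
Product: 4 (R)-2-methyl-10-phenyldecan-1-ol, via (7-phenylheptyl)magnesium bromide 3 (not isolated)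
Conditions: 1 (2.4 equiv), Mg, THF, 40 °C; then 2, Li2CuCl4 (cat.), THF, −78 °C → rt; aq. NH4Cl
Reagents that add atoms: none
Why: Copper-catalysed sp3–sp3 Grignard cross-coupling (Kochi–Fouquet–Schlosser type) displaces the primary bromide while the first equivalent of 3 masks the hydroxyl as its magnesium alkoxide; the stereocentre of 2 is not touched and becomes C8.

Step 2
Reactants: 4 (R)-2-methyl-10-phenyldecan-1-ol; 5 ethyl 2-(triphenyl-λ5-phosphanylidene)propanoate
Product: 7 ethyl (2E,4R)-2,4-dimethyl-12-phenyldodec-2-enoate, via (R)-2-methyl-10-phenyldecanal 6 (not isolated)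
Conditions: TEMPO (cat.), PhI(OAc)2, CH2Cl2, rt; then 5, rt → 40 °C
Reagents that add atoms: none
Why: Oxoammonium oxidation gives the α-branched aldehyde under non-basic conditions, and the stabilised α-methyl ylide olefinates it in the same flask (Wittig reaction) with the usual strong E preference, so the aldehyde has little chance to epimerise.

Step 3
Reactants: 7 ethyl (2E,4R)-2,4-dimethyl-12-phenyldodec-2-enoate
Product: 8 (2E,4R)-2,4-dimethyl-12-phenyldodec-2-en-1-ol
Conditions: i-Bu2AlH (2.2 equiv), CH2Cl2, −78 → 0 °C; aq. potassium sodium tartrate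
Reagents that add atoms: none
Why: i-Bu2AlH reduces the conjugated ester to the allylic alcohol by 1,2-hydride delivery without affecting the alkene geometry or the stereocentre.

Step 4
Reactants: 8 (2E,4R)-2,4-dimethyl-12-phenyldodec-2-en-1-ol
Product: 9 [(9R,10E)-12-bromo-9,11-dimethyldodec-10-en-1-yl]benzene
Conditions: CBr4, PPh3, CH2Cl2, 0 °C
Reagents that add atoms: carbon tetrabromide, BrC(Br)(Br)Br
Why: Appel bromination converts the primary allylic alcohol into the bromide by SN2 displacement of the oxyphosphonium group under neutral conditions, keeping the E geometry.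

Step 5
Reactants: 9 [(9R,10E)-12-bromo-9,11-dimethyldodec-10-en-1-yl]benzene; 10 (S)-4-benzyl-3-propionyloxazolidin-2-one
Product: 12 (S)-4-benzyl-3-[(2R,4E,6R)-2,4,6-trimethyl-14-phenyltetradec-4-enoyl]oxazolidin-2-one, via the sodium Z-enolate 11 (not isolated)
Conditions: 10 (1.5 equiv), NaN(SiMe3)2, THF, −78 °C; then 9, −78 → −40 °C
Reagents that add atoms: none
Why: In this Evans asymmetric alkylation the chelated sodium Z-enolate is attacked by the reactive allylic bromide on the face opposite the benzyl group of the (S)-auxiliary, which sets the new centre (C4 of the target) as R.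

Step 6
Reactants: 12 (S)-4-benzyl-3-[(2R,4E,6R)-2,4,6-trimethyl-14-phenyltetradec-4-enoyl]oxazolidin-2-one
Product: 14 (2R,4E,6R)-2,4,6-trimethyl-14-phenyltetradec-4-enoic acid, via the peroxy acid 13 (not isolated)
Conditions: LiOH, H2O2, THF/H2O, 0 °C; then aq. Na2SO3; aq. HCl
Reagents that add atoms: hydrogen peroxide, OO
Why: Hydroperoxide anion attacks the exocyclic imide carbonyl selectively (LiOH/H2O2 auxiliary cleavage) and sulfite reduces the peroxy acid, so the auxiliary is released without epimerising the α-centre and the unactivated alkene is left alone.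

Step 7
Reactants: 14 (2R,4E,6R)-2,4,6-trimethyl-14-phenyltetradec-4-enoic acid; 15 potassium 3-methoxy-3-oxopropanoate (potassium methyl malonate)
Product: 17 methyl (4R,6E,8R)-4,6,8-trimethyl-3-oxo-16-phenylhexadec-6-enoate, via the acyl imidazolide 16 (not isolated)
Conditions: 1,1'-carbonyldiimidazole, THF, rt; then 15, MgCl2, Et3N, MeCN, rt → 40 °C; aq. HCl
Reagents that add atoms: none
Why: In this Masamune–Brooks homologation the acyl imidazolide C-acylates the magnesium enolate of the malonate half ester and loss of CO2 gives the β-keto ester under near-neutral conditions that leave the α-methyl centre intact.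

Step 8
Reactants: 17 methyl (4R,6E,8R)-4,6,8-trimethyl-3-oxo-16-phenylhexadec-6-enoate
Product: 18 methyl (4R,6E,8R)-3,3-dimethoxy-4,6,8-trimethyl-16-phenylhexadec-6-enoate
Conditions: HC(OMe)3, MeOH, TsOH·H2O (cat.), rt; NaHCO3
Reagents that add atoms: trimethyl orthoformate, COC(OC)OC; methanol, CO
Why: Acid-catalysed ketalisation with the orthoformate as water scavenger gives the dimethyl ketal at room temperature, where enolisation of the β-keto ester runs toward C2 and not toward the C4 centre.

Step 9
Reactants: 18 methyl (4R,6E,8R)-3,3-dimethoxy-4,6,8-trimethyl-16-phenylhexadec-6-enoate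
Product: 19 methyl (4R,6E,8R)-3-hydroperoxy-3-methoxy-4,6,8-trimethyl-16-phenylhexadec-6-enoate (C3 epimers)
Conditions: H2O2 (anhydrous ethereal solution, excess), camphorsulfonic acid (cat.), Et2O, 0 °C; NaHCO3
Reagents that add atoms: hydrogen peroxide, OO
Why: In this acid-catalysed ketal exchange (perhydrolysis) the methoxy oxocarbenium ion from the ketal is trapped by the strongly nucleophilic H2O2 to give the hydroperoxy methyl ketal, without control at C3, which does not matter because C3 is equilibrated in step 12.

Step 10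
Reactants: 19 methyl (4R,6E,8R)-3-hydroperoxy-3-methoxy-4,6,8-trimethyl-16-phenylhexadec-6-enoate (C3 epimers)
Product: 21 methyl 2-[(4R,6S)-3-methoxy-4,6-dimethyl-6-[(2R)-2-methyl-10-phenyldecyl]-1,2-dioxan-3-yl]acetate (C3 epimers), via the C7 organomercury trifluoroacetate 20 (not isolated)
Conditions: Hg(O2CCF3)2 (1.05 equiv), CH2Cl2, −20 → 0 °C, short reaction time; then NaBH4, 3 M aq. NaOH, 0 °C
Reagents that add atoms: none
Why: The divalent mercury salt forms a mercurinium ion on the electron-rich trisubstituted C6=C7 alkene and the terminal oxygen of the C3 hydroperoxide opens it at the tertiary carbon C6 by anti addition, giving organomercurial 20, whose C7–Hg bond is then replaced by C–H with alkaline NaBH4 through the C7 radical, which also removes the transient C7 centre. The closest known reaction type is the intramolecular peroxymercuration–hydridodemercuration of unsaturated hydroperoxides and hydroperoxy ketals to 1,2-dioxanes. The 1,2-dioxane ring closes in the 6-exo-trig mode, with O1–C6 formed and C7 left outside the ring. The new C6 stereocentre is controlled by the auxiliary-derived C4 centre through a chair-like transition state with the C4 methyl group and the bulky mercurated C7 branch equatorial and the C6 methyl group axial, which corresponds to 6S (C4 methyl cis to the C6 side chain). The step needs Markovnikov regioselectivity, secured by the C6 methyl group, which puts the positive charge on C6 and disfavours the 7-endo path; chemoselectivity for the alkene over the phenyl ring and the acid-labile ketal, secured by one equivalent of the mercury salt at low temperature; and hydrogen transfer to the C7 radical faster than its attack on the O–O bond, favoured by cold, concentrated borohydride. Both C3 epimers should cyclise and are carried on together.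

Step 11
Reactants: 21 methyl 2-[(4R,6S)-3-methoxy-4,6-dimethyl-6-[(2R)-2-methyl-10-phenyldecyl]-1,2-dioxan-3-yl]acetate (C3 epimers)
Product: 22 2-[(4R,6S)-3-methoxy-4,6-dimethyl-6-[(2R)-2-methyl-10-phenyldecyl]-1,2-dioxan-3-yl]acetic acid (C3 epimers)
Conditions: LiOH, THF/H2O, 0 °C → rt; then cold dilute HCl to pH 3–4
Reagents that add atoms: lithium hydroxide, [Li+].[OH-]
Why: Saponification of the methyl ester is done on the peroxy ketal because neither peroxide carbon (C3, C6) carries hydrogen, so base-induced Kornblum–DeLaMare cleavage is impossible and the ring cannot open as a hemiketal would.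

Step 12
Reactants: 22 2-[(4R,6S)-3-methoxy-4,6-dimethyl-6-[(2R)-2-methyl-10-phenyldecyl]-1,2-dioxan-3-yl]acetic acid (C3 epimers)
Product: 23 2-[(3S,4R,6S)-3-hydroxy-4,6-dimethyl-6-[(2R)-2-methyl-10-phenyldecyl]-1,2-dioxan-3-yl]acetic acid (target)
Conditions: TsOH·H2O (cat.), MeCN/H2O, rt
Reagents that add atoms: water, O
Why: Acid-catalysed hydrolysis of the peroxy ketal through the peroxycarbenium ion (or the open δ-hydroperoxy ketone) exchanges OMe for OH, and because the hemiketal equilibrates, C3 should settle as the 3S anomer with axial OH (anomeric effect) and equatorial CH2CO2H.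

Compound list
1 | (7-bromoheptyl)benzene | BrCCCCCCCc1ccccc1 | starting material
2 | (S)-3-bromo-2-methylpropan-1-ol | C[C@H](CBr)CO | starting material
3 | (7-phenylheptyl)magnesium bromide | Br[Mg]CCCCCCCc1ccccc1 | intermediate (not isolated)
4 | (R)-2-methyl-10-phenyldecan-1-ol | C[C@H](CCCCCCCCc1ccccc1)CO | intermediate
5 | ethyl 2-(triphenyl-λ5-phosphanylidene)propanoate | CCOC(=O)C(C)=P(c1ccccc1)(c1ccccc1)c1ccccc1 | starting material
6 | (R)-2-methyl-10-phenyldecanal | C[C@H](CCCCCCCCc1ccccc1)C=O | intermediate (not isolated)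
7 | ethyl (2E,4R)-2,4-dimethyl-12-phenyldodec-2-enoate | C[C@H](CCCCCCCCc1ccccc1)/C=C(C)/C(=O)OCC | intermediate
8 | (2E,4R)-2,4-dimethyl-12-phenyldodec-2-en-1-ol | C[C@H](CCCCCCCCc1ccccc1)/C=C(C)/CO | intermediate
9 | [(9R,10E)-12-bromo-9,11-dimethyldodec-10-en-1-yl]benzene | C[C@H](CCCCCCCCc1ccccc1)/C=C(C)/CBr | intermediate
10 | (S)-4-benzyl-3-propionyloxazolidin-2-one | CCC(=O)N1[C@@H](Cc2ccccc2)COC1=O | starting material
11 | sodium (Z)-1-[(4S)-4-benzyl-2-oxo-1,3-oxazolidin-3-yl]prop-1-en-1-olate | C/C=C(\[O-])N1[C@@H](Cc2ccccc2)COC1=O.[Na+] | intermediate (not isolated)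
12 | (S)-4-benzyl-3-[(2R,4E,6R)-2,4,6-trimethyl-14-phenyltetradec-4-enoyl]oxazolidin-2-one | C[C@H](CCCCCCCCc1ccccc1)/C=C(C)/C[C@@H](C)C(=O)N1[C@@H](Cc2ccccc2)COC1=O | intermediate
13 | (2R,4E,6R)-2,4,6-trimethyl-14-phenyltetradec-4-eneperoxoic acid | C[C@H](CCCCCCCCc1ccccc1)/C=C(C)/C[C@@H](C)C(=O)OO | intermediate (not isolated)
14 | (2R,4E,6R)-2,4,6-trimethyl-14-phenyltetradec-4-enoic acid | C[C@H](CCCCCCCCc1ccccc1)/C=C(C)/C[C@@H](C)C(=O)O | intermediate
15 | potassium 3-methoxy-3-oxopropanoate | COC(=O)CC(=O)[O-].[K+] | starting material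
16 | 1-[(2R,4E,6R)-2,4,6-trimethyl-14-phenyltetradec-4-enoyl]-1H-imidazole | C[C@H](CCCCCCCCc1ccccc1)/C=C(C)/C[C@@H](C)C(=O)n1ccnc1 | intermediate (not isolated)
17 | methyl (4R,6E,8R)-4,6,8-trimethyl-3-oxo-16-phenylhexadec-6-enoate | C[C@H](CCCCCCCCc1ccccc1)/C=C(C)/C[C@@H](C)C(=O)CC(=O)OC | intermediate
18 | methyl (4R,6E,8R)-3,3-dimethoxy-4,6,8-trimethyl-16-phenylhexadec-6-enoate | C[C@H](CCCCCCCCc1ccccc1)/C=C(C)/C[C@@H](C)C(OC)(OC)CC(=O)OC | intermediate
19 | methyl (4R,6E,8R)-3-hydroperoxy-3-methoxy-4,6,8-trimethyl-16-phenylhexadec-6-enoate (C3 epimers) | C[C@H](CCCCCCCCc1ccccc1)/C=C(C)/C[C@@H](C)C(OC)(OO)CC(=O)OC | intermediate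
20 | methyl 2-[(4R,6R)-3-methoxy-4,6-dimethyl-6-{(1S,2R)-2-methyl-10-phenyl-1-[(trifluoroacetoxy)mercurio]decyl}-1,2-dioxan-3-yl]acetate (C3 epimers; same geometry at C6 as in 21, the descriptor changes only because Hg raises the rank of C7) | C[C@H](CCCCCCCCc1ccccc1)[C@H]([Hg]OC(=O)C(F)(F)F)[C@@]1(C)C[C@@H](C)C(OC)(CC(=O)OC)OO1 | intermediate (not isolated)
21 | methyl 2-[(4R,6S)-3-methoxy-4,6-dimethyl-6-[(2R)-2-methyl-10-phenyldecyl]-1,2-dioxan-3-yl]acetate (C3 epimers) | C[C@H](CCCCCCCCc1ccccc1)C[C@@]1(C)C[C@@H](C)C(OC)(CC(=O)OC)OO1 | intermediate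
22 | 2-[(4R,6S)-3-methoxy-4,6-dimethyl-6-[(2R)-2-methyl-10-phenyldecyl]-1,2-dioxan-3-yl]acetic acid (C3 epimers) | C[C@H](CCCCCCCCc1ccccc1)C[C@@]1(C)C[C@@H](C)C(OC)(CC(=O)O)OO1 | intermediate
23 | 2-[(3S,4R,6S)-3-hydroxy-4,6-dimethyl-6-[(2R)-2-methyl-10-phenyldecyl]-1,2-dioxan-3-yl]acetic acid | C[C@H](CCCCCCCCc1ccccc1)C[C@@]1(C)C[C@@H](C)[C@](O)(CC(=O)O)OO1 | target

Total step count: 12
Longest linear sequence: 12 steps (from 1 and 2 to 23); compounds 5, 10 and 15 enter as purchased.

Steps most likely to fail

Step 10. The peroxide may open the mercurinium ion at C6 with poor facial selectivity, or the C7 radical formed during demercuration may attack the O–O bond and open the ring to an epoxide. The fallback sets out from dimethyl ketal 18 and puts the peroxide on C6 first. Cobalt-catalysed hydroperoxysilylation of the C6=C7 alkene (Co(acac)2, O2, Et3SiH; Isayama–Mukaiyama reaction) should place the silylperoxy group on the tertiary carbon and give methyl (4R,8R)-3,3-dimethoxy-4,6,8-trimethyl-16-phenyl-6-[(triethylsilyl)peroxy]hexadecanoate F1 as both C6 epimers. Catalytic TsOH in CH2Cl2 containing methanol should then remove the silyl group to give the free hydroperoxide, methyl (4R,8R)-6-hydroperoxy-3,3-dimethoxy-4,6,8-trimethyl-16-phenylhexadecanoate F2, which displaces one methoxy group of the C3 ketal, so the ring closes at O2–C3 in place of O1–C6. This should give 21 together with its C6 epimer, methyl 2-[(4R,6R)-3-methoxy-4,6-dimethyl-6-[(2R)-2-methyl-10-phenyldecyl]-1,2-dioxan-3-yl]acetate F3, to be separated by chromatography. The route is rejoined at 21; no radical next to a peroxide is involved, at the price of no control at C6.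

Step 9. The ketal may lose methanol toward the conjugated enol ether instead of exchanging, or exchange twice to the bis-hydroperoxide. The fallback sets out from β-keto ester 17 and peroxidises the free ketone in methanol (urea–hydrogen peroxide, catalytic Sc(OTf)3, MeOH). There the hemiketal and oxocarbenium ion are intercepted by H2O2 and any enol ether can re-add methanol, so no isolated ketal has to survive an aprotic acidic medium. This direct hydroperoxyketalisation returns to the route at 19 and makes no new compound.

Step 12. Under aqueous acid the free acid may ring-open to the δ-hydroperoxy β-keto acid and decarboxylate, or the O–O bond may cleave heterolytically faster than the methoxy group exchanges. The fallback sets out from ester 21 and reverses the order of the two deprotections. The same acid hydrolysis on the ester, where no β-keto acid can arise, should give methyl 2-[(3S,4R,6S)-3-hydroxy-4,6-dimethyl-6-[(2R)-2-methyl-10-phenyldecyl]-1,2-dioxan-3-yl]acetate F4. The methyl ester is then cleaved at pH 7 with pig liver esterase in phosphate buffer, which avoids both strong base and acid on the hemiketal and returns to the route at 23.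

Further compounds
F1 | step 10 | methyl (4R,8R)-3,3-dimethoxy-4,6,8-trimethyl-16-phenyl-6-[(triethylsilyl)peroxy]hexadecanoate (C6 epimers) | C[C@H](CCCCCCCCc1ccccc1)CC(C)(OO[Si](CC)(CC)CC)C[C@@H](C)C(OC)(OC)CC(=O)OC
F2 | step 10 | methyl (4R,8R)-6-hydroperoxy-3,3-dimethoxy-4,6,8-trimethyl-16-phenylhexadecanoate (C6 epimers) | C[C@H](CCCCCCCCc1ccccc1)CC(C)(OO)C[C@@H](C)C(OC)(OC)CC(=O)OC
F3 | step 10 | methyl 2-[(4R,6R)-3-methoxy-4,6-dimethyl-6-[(2R)-2-methyl-10-phenyldecyl]-1,2-dioxan-3-yl]acetate (C3 epimers) | C[C@H](CCCCCCCCc1ccccc1)C[C@]1(C)C[C@@H](C)C(OC)(CC(=O)OC)OO1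
F0 | step 9 | none | none
F4 | step 12 | methyl 2-[(3S,4R,6S)-3-hydroxy-4,6-dimethyl-6-[(2R)-2-methyl-10-phenyldecyl]-1,2-dioxan-3-yl]acetate | C[C@H](CCCCCCCCc1ccccc1)C[C@@]1(C)C[C@@H](C)[C@](O)(CC(=O)OC)OO1
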